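**Retrosynthetic overview**
- Last key disconnection is the C8–O ester bond, made with inversion (Mitsunobu) from the 8-epi alcohol and (Z)-4-acetoxy-2-methylbut-2-enoic acid; the C12 acid then comes from SeO2/Pinnick oxidation of the C7 isopropenyl group.
- C6–O and C5: face-selective epoxidation of a 1,3-diene (Negishi coupling of an enol triflate), then formate hydrogenolysis of the alkenyl oxirane, which puts H on C5 anti to oxygen.
- C10 quaternary centre: conjugate reduction/aldol with acetaldehyde, then dehydration to the vinyl group.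
- C8–O: a new vinylogous silyloxylation of the through-conjugated silyl dienol ether of (R)-carvone.
- Rings: none is formed; the single cyclohexane ring and the C7 stereocentre are taken from (R)-carvone.

Convention and assumption (one line): the SMILES is read literally and ring positions carry elemane numbers (C10 = quaternary C with Me and vinyl, C9 = CH2, C8 = acyloxy carbon, C7 = carbon bearing the acrylic acid, C6 = carbinol, C5 = carbon bearing the hydroxy-isopropenyl group; carvone C2/C3/C4/C5/C6/C1 become C10/C9/C8/C7/C6/C5); Et3SiOOSiEt3 is assumed to be made beforehand from DABCO·2H2O2 and Et3SiCl.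

Target stereochemistry in these terms: C10 vinyl, C8–O and the C7 side chain are on one face; C10 methyl, C6–OH and the C5 side chain are on the other.

**Step 1**
Reactants: 1 (R)-(−)-carvone
Product: 3 through-conjugated trimethylsilyl dienol ether of carvone (C5–OSiMe3; C5=C10 and C9=C8 double bonds; C7 centre unchanged), via magnesium dienolate 2 (not isolated)
Conditions: MeMgBr (1.5 equiv), FeCl3 (5 mol %), Et2O, −20 °C; then Me3SiCl, Et3N, HMPA, −20 °C → rt
Reagents that add atoms: chlorotrimethylsilane, C[Si](C)(C)Cl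
Why: The MeMgBr/FeCl3 (Kharasch) base removes the γ-proton at C8 to give the thermodynamic through-conjugated dienolate, which is O-silylated (thermodynamic silyl dienol ether formation) without touching the stereocentre.

**Step 2**
Reactants: 3 through-conjugated trimethylsilyl dienol ether of carvone
Product: 4 (4S,5R)-2-methyl-5-(prop-1-en-2-yl)-4-(triethylsilyloxy)cyclohex-2-en-1-one (C8–OSiEt3 trans to the C7 isopropenyl)
Conditions: Et3SiOOSiEt3 (1.1 equiv), Me3SiOTf (5 mol %), CH2Cl2, −78 °C
Reagents that add atoms: bis(triethylsilyl) peroxide, CC[Si](CC)(CC)OO[Si](CC)(CC)CC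
Why: Proposed new method: a vinylogous Mukaiyama-type silyloxylation in which Me3SiOTf silylates one peroxide oxygen, the γ-carbon C8 of 3 attacks the other oxygen (SN2 at O) anti to the neighbouring C7 isopropenyl group so that C8–O is set trans to it, Et3SiOSiMe3 leaves and the oxocarbenium ion returns Me3Si+ to triflate to turn the catalyst over; the closest known reactions are the vinylogous Rubottom oxidation of silyl dienol ethers with peracids and the electrophilic hydroxylation of enolates with bis(trimethylsilyl) peroxide.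

**Step 3**
Reactants: 4 (4S,5R)-2-methyl-5-(prop-1-en-2-yl)-4-(triethylsilyloxy)cyclohex-2-en-1-one
Product: 6 β-hydroxy ketone bearing a 1-hydroxyethyl group on C10 cis to the C7 isopropenyl (C10 methyl trans; carbinol epimers), via lithium enolate 5 (not isolated)
Conditions: LiBH(s-Bu)3 (1.1 equiv), THF, −78 °C; then CH3CHO, −78 °C; H2O work-up
Reagents that add atoms: acetaldehyde, CC=O
Why: 1,4-Hydride delivery to the β-unsubstituted enone gives the C10 enolate regiospecifically, and the aldol addition (reductive aldol reaction) occurs by axial attack on the half-chair with equatorial C7 isopropenyl and C8–OSiEt3, which places the new arm on the isopropenyl face and the methyl on the other.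

**Step 4**
Reactants: 6 β-hydroxy ketone bearing a 1-hydroxyethyl group on C10
Product: 7 2-ethenyl-2-methyl-5-(prop-1-en-2-yl)-4-(triethylsilyloxy)cyclohexan-1-one (vinyl cis and OSiEt3 trans to the isopropenyl)
Conditions: Ph2S[OC(CF3)2Ph]2, CH2Cl2, 0 °C → rt
Reagents that add atoms: none
Why: Sulfurane-mediated dehydration (Martin sulfurane) of the secondary alcohol can only eliminate toward the methyl group because C10 is quaternary, so the C10 vinyl group forms without touching a stereocentre.

**Step 5**
Reactants: 7 2-ethenyl-2-methyl-5-(prop-1-en-2-yl)-4-(triethylsilyloxy)cyclohexan-1-one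
Product: 9 enol triflate of 7 (C5–OSO2CF3; C5=C6), via potassium enolate 8 (not isolated)
Conditions: KN(SiMe3)2, THF, −78 °C; then PhNTf2, −78 → 0 °C
Reagents that add atoms: N-phenylbis(trifluoromethanesulfonimide), O=S(=O)(N(c1ccccc1)S(=O)(=O)C(F)(F)F)C(F)(F)F
Why: The ketone can enolise only toward C6 because C10 is quaternary, so deprotonation and O-triflation give a single enol triflate (enol triflate formation).

**Step 6**
Reactants: 10 2-bromoprop-2-en-1-ol
Product: 11 (2-bromoallyloxy)(tert-butyl)dimethylsilane
Conditions: t-BuMe2SiCl, imidazole, CH2Cl2, 0 °C → rt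
Reagents that add atoms: tert-butylchlorodimethylsilane, CC(C)(C)[Si](C)(C)Cl
Why: Routine silylation of a primary allylic alcohol (silyl ether formation).

**Step 7**
Reactants: 9 enol triflate of 7; 11 (2-bromoallyloxy)(tert-butyl)dimethylsilane
Product: 14 1,3-diene in which C5 carries the 3-(tert-butyldimethylsilyloxy)prop-1-en-2-yl group (C5=C6 kept), via alkenyllithium 12 (not isolated), via alkenylzinc bromide 13 (not isolated)
Conditions: 11, t-BuLi (2.1 equiv), Et2O, −78 °C; ZnBr2, THF, −78 → 0 °C; then 9, Pd(PPh3)4 (5 mol %), THF, 50 °C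
Reagents that add atoms: none
Why: Bromine–lithium exchange, transmetalation to zinc (which suppresses β-elimination of the silyloxy group) and Negishi coupling with the enol triflate under zerovalent palladium catalysis form the C5–C4 bond without creating a stereocentre.

**Step 8**
Reactants: 14 1,3-diene
Product: 15 alkenyl oxirane (C5–C6 epoxide with oxygen on the face of the C10 methyl, anti to C10 vinyl and C7 isopropenyl)
Conditions: 3-ClC6H4CO3H (m-CPBA, 1.0 equiv), NaHCO3, CH2Cl2, −20 °C
Reagents that add atoms: 3-chloroperoxybenzoic acid, OOC(=O)c1cccc(Cl)c1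
Why: Peracid epoxidation (Prilezhaev reaction) is fastest at the only trisubstituted ring alkene and occurs opposite the pseudoaxial C10 vinyl group, which sets C6–O and places the oxygen where the next step will fix C5.

**Step 9**
Reactants: 15 alkenyl oxirane
Product: 16 homoallylic alcohol (C6–OH, C5 side chain, C8–OSiEt3 and C10 methyl on one face; C7 isopropenyl and C10 vinyl on the other)
Conditions: Pd2(dba)3·CHCl3 (2.5 mol %), n-Bu3P (10 mol %), HCO2H, Et3N, 1,4-dioxane, rt
Reagents that add atoms: none
Why: Zerovalent palladium ionises the allylic C5–O bond with inversion and the palladium hydride formed from formate delivers H to the more substituted terminus C5 on the metal face (Tsuji-type formate hydrogenolysis of an alkenyl oxirane), so H enters anti to oxygen, the C5 side chain ends cis to the retained C6–OH and the 1,1-disubstituted alkene is kept.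

**Step 10**
Reactants: 16 homoallylic alcohol
Product: 17 6,8-diol (16 without the SiEt3 group; C8–OH still trans to the C7 isopropenyl)
Conditions: pyridinium p-toluenesulfonate (10 mol %), MeOH/CH2Cl2, 0 °C
Reagents that add atoms: none
Why: Mild acid methanolysis cleaves the secondary triethylsilyl ether much faster than the primary tert-butyldimethylsilyl ether (selective desilylation).

**Step 11**
Reactants: 18 3-methylfuran-2(5H)-one
Product: 21 4-methoxybenzyl (Z)-4-acetoxy-2-methylbut-2-enoate, via potassium carboxylate 19 (not isolated), via hydroxy ester 20 (not isolated)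
Conditions: KOH (1.0 equiv), MeOH/H2O, 0 °C, evaporate; 4-MeOC6H4CH2Cl, n-Bu4NI (cat.), DMF, 0 °C; then Ac2O, pyridine, 4-(dimethylamino)pyridine (cat.), 0 °C
Reagents that add atoms: potassium hydroxide, [K+].[OH-]; 4-methoxybenzyl chloride, COc1ccc(CCl)cc1; acetic anhydride, CC(=O)OC(C)=O
Why: Saponification opens the butenolide so that the ring cis geometry becomes the (Z)-alkene, and carboxylate O-alkylation followed at once by acetylation traps the open form before it can relactonise (ester formation and acylation).

**Step 12**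
Reactants: 21 4-methoxybenzyl (Z)-4-acetoxy-2-methylbut-2-enoate
Product: 22 (Z)-4-acetoxy-2-methylbut-2-enoic acid
Conditions: CF3CO2H, anisole, CH2Cl2, 0 °C
Reagents that add atoms: none
Why: Acidolysis of the 4-methoxybenzyl ester with a cation scavenger frees the acid without touching the acetate or the (Z)-alkene.

**Step 13**
Reactants: 17 6,8-diol; 22 (Z)-4-acetoxy-2-methylbut-2-enoic acid
Product: 23 C8 (Z)-4-acetoxy-2-methylbut-2-enoate ester with C8–O now cis to the C7 isopropenyl (C6–OH free; C15–OSi-t-BuMe2)
Conditions: PPh3, i-PrO2CN=NCO2i-Pr (DIAD), toluene, 0 °C → rt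
Reagents that add atoms: none
Why: Mitsunobu esterification activates the less hindered equatorial C8 hydroxyl (C6–OH is flanked by two branched carbons) and the carboxylate of 22 displaces it with inversion (SN2), forming the C8–O bond cis to the C7 side chain without ever activating the isomerisation-prone (Z)-acid.

**Step 14**
Reactants: 23 C8 ester
Product: 24 enal (C7 isopropenyl methyl oxidised to CHO; C11=C13 methylene kept)
Conditions: SeO2 (1.2 equiv), 1,4-dioxane, 80 °C
Reagents that add atoms: selenium dioxide, O=[Se]=O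
Why: SeO2 allylic oxidation (ene reaction then [2,3]-sigmatropic shift) attacks the only unfunctionalised isopropenyl group, since the vinyl group has no allylic hydrogen, the C5 side-chain alkene is deactivated by its allylic silyloxy group and the enoate is electron-poor.

**Step 15**
Reactants: 24 enal
Product: 25 acrylic acid with the C15 silyl ether still in place
Conditions: NaClO2, NaH2PO4, 2-methylbut-2-ene, t-BuOH/H2O, 0 °C
Reagents that add atoms: sodium chlorite, [Na+].[O-]Cl=O
Why: Pinnick oxidation converts the enal into the acrylic acid under buffered conditions while 2-methylbut-2-ene scavenges HOCl, leaving alkenes, esters and the silyl ether intact.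

**Step 16**
Reactants: 25 acrylic acid with the C15 silyl ether
Product: 26 target, 2-[(1S,2R,3S,4R,6R)-6-{[(2Z)-4-acetoxy-2-methylbut-2-enoyl]oxy}-4-ethenyl-2-hydroxy-3-(3-hydroxyprop-1-en-2-yl)-4-methylcyclohexyl]prop-2-enoic acid
Conditions: HF·pyridine, pyridine, THF, 0 °C
Reagents that add atoms: none
Why: Buffered fluoride cleaves the primary allylic silyl ether (desilylation) under conditions mild enough to avoid acyl migration and closure of the hydroxy acid to the 6,12-lactone.

**Compound list**
1 | (R)-(−)-carvone, (5R)-2-methyl-5-(prop-1-en-2-yl)cyclohex-2-en-1-one | CC1=CC[C@@H](C(C)=C)CC1=O | starting material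
2 | bromomagnesium through-conjugated dienolate of 1 (C5–OMgBr) | Br[Mg]OC1=C(C)C=C[C@@H](C(C)=C)C1 | intermediate
3 | 2-methyl-5-(prop-1-en-2-yl)-1-(trimethylsilyloxy)cyclohexa-1,3-diene, C7 centre as in 1 | C[Si](C)(C)OC1=C(C)C=C[C@@H](C(C)=C)C1 | intermediate
4 | (4S,5R)-2-methyl-5-(prop-1-en-2-yl)-4-(triethylsilyloxy)cyclohex-2-en-1-one | CC1=C[C@H](O[Si](CC)(CC)CC)[C@@H](C(C)=C)CC1=O | intermediate
5 | lithium enolate from conjugate reduction of 4 (C5–OLi, C5=C10) | [Li]OC1=C(C)C[C@H](O[Si](CC)(CC)CC)[C@@H](C(C)=C)C1 | intermediate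
6 | 2-(1-hydroxyethyl)-2-methyl-5-(prop-1-en-2-yl)-4-(triethylsilyloxy)cyclohexan-1-one, hydroxyethyl cis and OSiEt3 trans to isopropenyl, carbinol epimers | CC(O)[C@@]1(C)C[C@H](O[Si](CC)(CC)CC)[C@@H](C(C)=C)CC1=O | intermediate
7 | 2-ethenyl-2-methyl-5-(prop-1-en-2-yl)-4-(triethylsilyloxy)cyclohexan-1-one, vinyl cis and OSiEt3 trans to isopropenyl | C=C[C@@]1(C)C[C@H](O[Si](CC)(CC)CC)[C@@H](C(C)=C)CC1=O | intermediate
8 | potassium enolate of 7 (C5–OK, C5=C6) | C=C[C@@]1(C)C[C@H](O[Si](CC)(CC)CC)[C@@H](C(C)=C)C=C1O[K] | intermediate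
9 | enol triflate of 7 (C5–OSO2CF3, C5=C6) | C=C[C@@]1(C)C[C@H](O[Si](CC)(CC)CC)[C@@H](C(C)=C)C=C1OS(=O)(=O)C(F)(F)F | intermediate
10 | 2-bromoprop-2-en-1-ol | C=C(Br)CO | starting material
11 | (2-bromoallyloxy)(tert-butyl)dimethylsilane | C=C(Br)CO[Si](C)(C)C(C)(C)C | intermediate
12 | [3-(tert-butyldimethylsilyloxy)prop-1-en-2-yl]lithium | [Li]C(=C)CO[Si](C)(C)C(C)(C)C | intermediate
13 | [3-(tert-butyldimethylsilyloxy)prop-1-en-2-yl]zinc bromide | Br[Zn]C(=C)CO[Si](C)(C)C(C)(C)C | intermediate
14 | 1,3-diene: 9 with OSO2CF3 replaced by the 3-(tert-butyldimethylsilyloxy)prop-1-en-2-yl group | C=C[C@@]1(C)C[C@H](O[Si](CC)(CC)CC)[C@@H](C(C)=C)C=C1C(=C)CO[Si](C)(C)C(C)(C)C | intermediate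
15 | alkenyl oxirane: C5–C6 epoxide of 14, oxygen on the C10-methyl face | C=C[C@@]1(C)C[C@H](O[Si](CC)(CC)CC)[C@@H](C(C)=C)[C@@H]2O[C@@]21C(=C)CO[Si](C)(C)C(C)(C)C | intermediate
16 | homoallylic alcohol: C6–OH, C5 side chain and C8–OSiEt3 on the C10-methyl face; C7 isopropenyl and C10 vinyl on the other | C=C[C@@]1(C)C[C@H](O[Si](CC)(CC)CC)[C@@H](C(C)=C)[C@H](O)[C@@H]1C(=C)CO[Si](C)(C)C(C)(C)C | intermediate
17 | 6,8-diol: 16 with free C8–OH (trans to C7 isopropenyl) | C=C[C@@]1(C)C[C@H](O)[C@@H](C(C)=C)[C@H](O)[C@@H]1C(=C)CO[Si](C)(C)C(C)(C)C | intermediate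
18 | 3-methylfuran-2(5H)-one | CC1=CCOC1=O | starting material
19 | potassium (Z)-4-hydroxy-2-methylbut-2-enoate | [K+].[O-]C(=O)/C(C)=C\CO | intermediate
20 | 4-methoxybenzyl (Z)-4-hydroxy-2-methylbut-2-enoate | COc1ccc(COC(=O)/C(C)=C\CO)cc1 | intermediate
21 | 4-methoxybenzyl (Z)-4-acetoxy-2-methylbut-2-enoate | COc1ccc(COC(=O)/C(C)=C\COC(C)=O)cc1 | intermediate
22 | (Z)-4-acetoxy-2-methylbut-2-enoic acid | OC(=O)/C(C)=C\COC(C)=O | intermediate
23 | C8 (Z)-4-acetoxy-2-methylbut-2-enoate of 17, C8–O inverted (cis to C7 isopropenyl) | C=C[C@@]1(C)C[C@@H](OC(=O)/C(C)=C\COC(C)=O)[C@@H](C(C)=C)[C@H](O)[C@@H]1C(=C)CO[Si](C)(C)C(C)(C)C | intermediate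
24 | enal: 23 with the C7 side chain as 3-oxoprop-1-en-2-yl | C=C[C@@]1(C)C[C@@H](OC(=O)/C(C)=C\COC(C)=O)[C@@H](C(=C)C=O)[C@H](O)[C@@H]1C(=C)CO[Si](C)(C)C(C)(C)C | intermediate
25 | acrylic acid: 24 with CHO oxidised to CO2H, C15 silyl ether kept | C=C[C@@]1(C)C[C@@H](OC(=O)/C(C)=C\COC(C)=O)[C@@H](C(=C)C(=O)O)[C@H](O)[C@@H]1C(=C)CO[Si](C)(C)C(C)(C)C | intermediate
26 | CNP0261293.1, 2-[(1S,2R,3S,4R,6R)-6-{[(2Z)-4-acetoxy-2-methylbut-2-enoyl]oxy}-4-ethenyl-2-hydroxy-3-(3-hydroxyprop-1-en-2-yl)-4-methylcyclohexyl]prop-2-enoic acid | C=C[C@@]1(C)C[C@@H](OC(=O)/C(C)=C\COC(C)=O)[C@@H](C(=C)C(=O)O)[C@H](O)[C@@H]1C(=C)CO | target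

**Step count**
Total steps: 16. Longest linear sequence: 13 (steps 1–5, 7–10, 13–16).

**Three steps most likely to fail**

Step 2 (the proposed new vinylogous silyloxylation) may give α-attack at C10, over-oxidation or no turnover. The fallback uses known chemistry and sets out from 3: vinylogous Rubottom oxidation with m-CPBA/NaHCO3 in CH2Cl2 at −20 °C, followed by a fluoride work-up, gives (4S,5R)-4-hydroxy-2-methyl-5-(prop-1-en-2-yl)cyclohex-2-en-1-one F1, and silylation with Et3SiCl/imidazole brings it back to the route at 4.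

Step 13 (Mitsunobu inversion at C8) requires the carboxylate to enter axially, syn to the axial C10 vinyl group, with a fairly weak acid; elimination or no reaction is possible. The fallback sets out from 17 and separates inversion from acylation: oxidation with 2,2,6,6-tetramethylpiperidin-1-oxyl (cat.)/PhI(OAc)2 at the less hindered C8 carbinol gives the 6-hydroxy-8-ketone F2. Reduction with LiBH(s-Bu)3 at −78 °C, from the face away from the axial C10 vinyl, gives the 8-epi-6,8-diol F3 (C8–OH cis to the C7 isopropenyl). Yamaguchi esterification with 22 (2,4,6-trichlorobenzoyl chloride, Et3N, then 4-(dimethylamino)pyridine) returns to the route at 23.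

Step 14 (late SeO2 oxidation) may suffer from poor site selectivity among four alkenes, over-oxidation or Z/E isomerisation of the enoate. The fallback sets out from 23: ene-type allylic chlorination of the C7 isopropenyl with N-chlorosuccinimide and catalytic PhSeCl gives the allylic chloride F4, and oxidation of this chloride with N-methylmorpholine N-oxide in MeCN comes back to the route at 24.

**Further compounds**
F1 | step 2 | (4S,5R)-4-hydroxy-2-methyl-5-(prop-1-en-2-yl)cyclohex-2-en-1-one | CC1=C[C@H](O)[C@@H](C(C)=C)CC1=O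
F2 | step 13 | 6-hydroxy-8-ketone from 17 (C8 carbinol oxidised, C15 silyl ether kept) | C=C[C@@]1(C)CC(=O)[C@@H](C(C)=C)[C@H](O)[C@@H]1C(=C)CO[Si](C)(C)C(C)(C)C
F3 | step 13 | 8-epi-6,8-diol (C8–OH cis to the C7 isopropenyl) | C=C[C@@]1(C)C[C@@H](O)[C@@H](C(C)=C)[C@H](O)[C@@H]1C(=C)CO[Si](C)(C)C(C)(C)C
F4 | step 14 | allylic chloride: 23 with the C7 side chain as 3-chloroprop-1-en-2-yl | C=C[C@@]1(C)C[C@@H](OC(=O)/C(C)=C\COC(C)=O)[C@@H](C(=C)CCl)[C@H](O)[C@@H]1C(=C)CO[Si](C)(C)C(C)(C)C
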